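**Nothing vanishes.** Every unit of substrate charged stays in the flask. So what eta shows neither as substrate nor as single product at 1.33 min, 33.0%, sits elsewhere. Eta cannot part side product from isomer of the product, so we call the two together the loss.

**Your bench.** These flasks will have run 5.0 min when you come.

| setting | eta | spring | summer | winter | dusk |
|---|---|---|---|---|---|
| substrate | 0.11 M | 0.10 M | 0.030 M | 0.10 M | 0.030 M |
| reagent | 0.20 M | 0.200 M | 0.200 M | 0.100 M | 0.100 M |
| temperature | 5 °C | 5 °C | 5 °C | 5 °C | 5 °C |
| remark | run made earlier |  |  |  |  |
| time |  | 5.0 min | 5.0 min | 5.0 min | 5.0 min |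

- eta (time / min: single product / %, substrate / %): 0.250: 42, 51; 0.500: 51, 28; 1.33: 64, 3; 3.00: 61, 0

(scatter of a reading: 1.5 percentage points)

- percent here means substrate units held: one side product counts as two
- the earlier runs were read with a standard deviation of 1.5 percentage points
- reactions considered so far: substrate + reagent -> single product; reagent + single product -> bis adduct; reagent + bis adduct -> tris adduct; reagent + tris adduct -> tetra adduct; substrate + single product -> side product; single product <-> isomer of the product

1. all flasks from highest to lowest amount of single product, in percent of the substrate charged, at 5.0 min (spring / summer / winter / dusk)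
2. the amount of single product, in percent of the substrate charged of the flask you put first, at 5.0 min
3. the amount of single product, in percent of the substrate charged of the flask you put last, at 5.0 min

**Our gauge.** Substrate is taken both by reagent and by single product, so the loss should follow c(single product) over c(reagent). We replace each curve by its mean: the first then goes with the substrate charge, the second with the reagent charge. The loss gauge is eta's loss divided by eta's ratio of substrate charge to reagent charge, 60.0%. Times each flask's own ratio, it gives summer 9.00%, dusk 18.0%, spring 30.0% and winter 60.0%. The swap is weakest in winter, whose ratio is the highest.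

**The forecast.** It says dusk > summer > spring > winter, with 72% and 41%, holding that “Bis loss to 5 min costs summer most”. Our gauge alone has summer losing less than dusk, so there we differ.

**The result.** The flasks give dusk > summer > spring > winter, with 67.9% and 44.5%.

    substrate + reagent → single product (k = 0.252 M⁻¹ s⁻¹, Ea = 41.0 kJ mol⁻¹)
    reagent + single product → bis adduct (k = 0.00894 M⁻¹ s⁻¹, Ea = 47.0 kJ mol⁻¹)
    reagent + bis adduct → tris adduct (k = 0.486 M⁻¹ s⁻¹, Ea = 48.0 kJ mol⁻¹)
    reagent + tris adduct → tetra adduct (k = 0.699 M⁻¹ s⁻¹, Ea = 40.0 kJ mol⁻¹)
    substrate + single product → side product (k = 0.114 M⁻¹ s⁻¹, Ea = 54.0 kJ mol⁻¹)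
    single product ⇌ isomer of the product (K = 0.110, k = 0.0197 s⁻¹, Ea = 80.0 kJ mol⁻¹, ΔH = −55.0 kJ mol⁻¹)
    (constants at 5 °C)

**Against the gauge.** In dusk, substrate, the limiting reagent, is down to 0.23%, and side product plus isomer of the product come to 20.1% against the gauge's 18.0%. Winter holds 50.1% of them against 60.0%. Summer holds 26.4% of tetra adduct, dusk 9.65%. A neighbour of winter charged with 0.17 M of reagent has a gauge of 35.3%; it holds 32.5% of the two, and 56.5% of single product.

All runs were computed with made-up constants.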